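**Remark.** From the SMILES the target is the (2S,3R,4S)-oxolane with aryl, acyloxymethyl and hydroxyl all cis. The four starting materials are taken to be commercial, and diazomethane is used as a freshly prepared ethereal solution.

**Plan**
- Retrosynthetic cuts, in order: the ester C–O bond (3,4-dimethoxybenzoyl chloride); the C4–H bond of the carbinol (C4 carried as a ketone); the ring bond O1–C5; the bond C4–C5 (C5 from diazomethane); the bond C2–C3 (aldol).
- Enabling feature: in the oxolane, C5 is an unsubstituted CH2 between the ring oxygen O1 and the carbinol carbon C4. C4 can therefore be carried as a ketone and C5 as the diazo carbon of a diazomethyl ketone, whose carbenoid inserts into the O–H bond of the benzylic C2 hydroxyl five atoms away.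
- Forward: an auxiliary-controlled syn aldol reaction joins C2–C3; the acid is homologated to the diazoketone; rhodium-carbenoid O–H insertion closes the only ring as an oxolan-3-one; ketone reduction, debenzylation and selective esterification finish.
- Stereochemistry: C2 and C3 are set together in the Evans syn aldol step by the (S)-4-benzyloxazolidinone. C4 is relayed from them: a bulky hydride adds to the ring ketone anti to the two cis substituents, giving the all-cis triad.
- Helpers removed later: the C4 ketone (step 8), the silyl ether (step 6), the benzyl ether (step 9).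

Key step: step 7

**Step 1**
Reactants: 1 3-(benzyloxy)propanoic acid; 2 (S)-4-benzyloxazolidin-2-one
Product: 4 (S)-4-benzyl-3-[3-(benzyloxy)propanoyl]oxazolidin-2-one, via mixed pivalic anhydride 3 (not isolated)
Conditions: PivCl, Et3N, THF, −20 °C; then LiCl, 2, −20 °C to rt
Reagents that add atoms: pivaloyl chloride CC(C)(C)C(=O)Cl (its atoms stay only in intermediate 3)
Why: N-Acylation of the oxazolidinone by a mixed pivalic anhydride with LiCl/Et3N activation is the standard way to load an acid on an Evans auxiliary, and the hindered pivaloyl carbonyl of 3 directs attack to the 3-(benzyloxy)propanoyl carbonyl.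

**Step 2**
Reactants: 4 (S)-4-benzyl-3-[3-(benzyloxy)propanoyl]oxazolidin-2-one; 5 3,4-dimethoxybenzaldehyde
Product: 8 (S)-4-benzyl-3-[(2S,3S)-2-[(benzyloxy)methyl]-3-(3,4-dimethoxyphenyl)-3-hydroxypropanoyl]oxazolidin-2-one, via dibutylboron Z-enolate 6 (not isolated), via dibutylboron aldolate 7 (not isolated)
Conditions: Bu2BOTf, i-Pr2NEt, CH2Cl2, −78 to 0 °C; then 5, −78 to 0 °C; then pH 7 buffer, MeOH, 30% H2O2, 0 °C
Reagents that add atoms: dibutylboron triflate CCCCB(CCCC)OS(=O)(=O)C(F)(F)F (its boron stays only in intermediates 6 and 7)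
Why: Evans syn aldol reaction: soft enolisation gives the Z-enolate 6, which adds to the aldehyde through a chair Zimmerman–Traxler transition state on the enolate face away from the benzyl group of the auxiliary, so the (S)-auxiliary sets both new stereocentres (2S,3S, syn) in one event, while the covalent boron enolate at low temperature should not expel the β-benzyloxy group.

**Step 3**
Reactants: 8 the syn aldol adduct
Product: 9 (S)-4-benzyl-3-[(2S,3S)-2-[(benzyloxy)methyl]-3-[(tert-butyldimethylsilyl)oxy]-3-(3,4-dimethoxyphenyl)propanoyl]oxazolidin-2-one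
Conditions: TBSOTf, 2,6-lutidine, CH2Cl2, −78 to 0 °C
Reagents that add atoms: tert-butyldimethylsilyl triflate CC(C)(C)[Si](C)(C)OS(=O)(=O)C(F)(F)F
Why: Silyl ether formation with a silyl triflate and a hindered pyridine base masks the secondary benzylic hydroxyl so that the carboxyl group can be activated in step 5.

**Step 4**
Reactants: 9 the silylated imide
Product: 11 (2S,3S)-2-[(benzyloxy)methyl]-3-[(tert-butyldimethylsilyl)oxy]-3-(3,4-dimethoxyphenyl)propanoic acid, via peroxy acid 10 (not isolated)
Conditions: LiOH, 30% H2O2, THF/H2O (3:1), 0 °C; then aq. Na2SO3; then 1 M HCl to pH 3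
Reagents that add atoms: hydrogen peroxide OO (as LiOOH it supplies the carboxyl OH oxygen)
Why: Hydroperoxide cleavage of an N-acyloxazolidinone: the weakly basic, strongly nucleophilic LiOOH attacks the exocyclic carbonyl without epimerising the α-centre, the peroxy acid 10 is reduced by sulfite, and the auxiliary 2 is recovered.

**Step 5**
Reactants: 11 the silyloxy acid
Product: 13 (3S,4S)-3-[(benzyloxy)methyl]-4-[(tert-butyldimethylsilyl)oxy]-1-diazo-4-(3,4-dimethoxyphenyl)butan-2-one, via mixed carbonic anhydride 12 (not isolated)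
Conditions: i-BuOCOCl, Et3N, THF, −15 °C; then CH2N2, Et2O, −15 °C to rt
Reagents that add atoms: diazomethane C=[N+]=[N-]; isobutyl chloroformate CC(C)COC(=O)Cl (its atoms stay only in intermediate 12)
Why: C-Acylation of diazomethane by a mixed carbonic anhydride (first stage of the Arndt–Eistert sequence) gives the diazomethyl ketone under mild, base-buffered conditions that leave the silyl and benzyl ethers and the α-stereocentre untouched.

**Step 6**
Reactants: 13 the silyloxy diazoketone
Product: 14 (3S,4S)-3-[(benzyloxy)methyl]-1-diazo-4-(3,4-dimethoxyphenyl)-4-hydroxybutan-2-one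
Conditions: Bu4NF, AcOH (1:1), THF, 0 °C to rt
Reagents that add atoms: none
Why: Fluoride-induced desilylation, buffered with acetic acid so that the medium is neither basic enough for retro-aldol cleavage or β-elimination nor acidic enough to protonate the diazo carbon, frees the hydroxyl for the insertion.

**Step 7**
Reactants: 14 the hydroxy diazoketone
Product: 15 (4S,5S)-4-[(benzyloxy)methyl]-5-(3,4-dimethoxyphenyl)oxolan-3-one (4,5-cis)
Conditions: Rh2(OAc)4 (1 mol%), CH2Cl2, rt, slow addition of 14
Reagents that add atoms: none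
Why: Rh2(OAc)4 (divalent rhodium) decomposes the diazoketone with loss of N2 to an electrophilic rhodium carbenoid at the terminal carbon; the benzylic hydroxyl oxygen, five atoms away, adds to this carbon to give a cyclic oxonium ylide, and a 1,2-proton shift releases the catalyst and the ketone, so the O–CH2 bond of the oxolane is made. The closest known reaction type is the rhodium-carboxylate-catalysed intramolecular O–H insertion of β'-hydroxy-α-diazoketones to oxolan-3-ones. The single ring closed, the oxolane, forms in a 5-exo-trig-like mode, the oxygen attacking the carbenoid carbon with the Rh=C bond outside the forming ring. No new stereocentre is created; the two centres from step 2 are retained because the conditions are neutral, and the ketone formed next to them is the temporary oxidation level that lets step 8 relay their configuration to the third centre. The step needs chemoselectivity for O–H insertion over cycloaddition to the dimethoxyphenyl ring (Buchner reaction), over ylide formation at the benzyl ether oxygen and over C–H insertion; the free hydroxyl is the most nucleophilic site, its ylide collapses irreversibly by proton transfer whereas an ether ylide reverts, and the moderately electrophilic acetate-ligated carbenoid at room temperature with slow addition favours this pathway.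

**Step 8**
Reactants: 15 the oxolan-3-one
Product: 16 (3S,4R,5S)-4-[(benzyloxy)methyl]-5-(3,4-dimethoxyphenyl)oxolan-3-ol (all-cis)
Conditions: LiBH(s-Bu)3, THF, −78 °C; then NaOH, H2O2, 0 °C
Reagents that add atoms: none
Why: Substrate-controlled reduction of a cyclic ketone by a bulky trialkylborohydride (L-Selectride): the hydride adds to the carbonyl from the face opposite the cis benzyloxymethyl and aryl groups, so the new carbinol centre (3S) is set by the two existing ring stereocentres with its hydroxyl cis to both, and at −78 °C the reagent should not enolise the adjacent centre.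

**Step 9**
Reactants: 16 the all-cis benzyl ether
Product: 17 (3S,4R,5S)-5-(3,4-dimethoxyphenyl)-4-(hydroxymethyl)oxolan-3-ol (all-cis diol)
Conditions: H2 (1 atm), 10% Pd/C, EtOAc, rt
Reagents that add atoms: none
Why: Hydrogenolysis of the primary benzyl ether over Pd/C; under neutral conditions at 1 atm the hindered secondary benzylic C–O bond of the oxolane ring should be cleaved far more slowly, and the stereocentres are untouched.

**Step 10**
Reactants: 17 the all-cis diol; 18 3,4-dimethoxybenzoyl chloride
Product: 19 [(2S,3R,4S)-2-(3,4-dimethoxyphenyl)-4-hydroxyoxolan-3-yl]methyl 3,4-dimethoxybenzoate (target)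
Conditions: 18 (1.05 equiv), 2,4,6-collidine, CH2Cl2, −40 to 0 °C
Reagents that add atoms: none
Why: Esterification with an aroyl chloride under kinetic control: with one equivalent of 18 and a hindered pyridine base at low temperature the primary hydroxyl should be acylated in preference to the secondary ring hydroxyl, which completes the target.

**Compound list**
1 | 3-(benzyloxy)propanoic acid | OC(=O)CCOCc1ccccc1 | starting material
2 | (S)-4-benzyloxazolidin-2-one | O=C1N[C@@H](Cc2ccccc2)CO1 | starting material
3 | 3-(benzyloxy)propanoic pivalic anhydride (not isolated) | CC(C)(C)C(=O)OC(=O)CCOCc1ccccc1 | intermediate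
4 | (S)-4-benzyl-3-[3-(benzyloxy)propanoyl]oxazolidin-2-one | O=C(CCOCc1ccccc1)N1[C@@H](Cc2ccccc2)COC1=O | intermediate
5 | 3,4-dimethoxybenzaldehyde (veratraldehyde) | COc1ccc(C=O)cc1OC | starting material
6 | dibutylboron Z-enolate of 4 (not isolated) | CCCCB(CCCC)O/C(=C\COCc1ccccc1)N1[C@@H](Cc2ccccc2)COC1=O | intermediate
7 | dibutylboron aldolate of 8 (not isolated) | C(OCc1ccccc1)[C@@H]([C@H](OB(CCCC)CCCC)c1ccc(OC)c(OC)c1)C(=O)N1[C@@H](Cc2ccccc2)COC1=O | intermediate
8 | (S)-4-benzyl-3-[(2S,3S)-2-[(benzyloxy)methyl]-3-(3,4-dimethoxyphenyl)-3-hydroxypropanoyl]oxazolidin-2-one (syn aldol) | C(OCc1ccccc1)[C@@H]([C@H](O)c1ccc(OC)c(OC)c1)C(=O)N1[C@@H](Cc2ccccc2)COC1=O | intermediate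
9 | (S)-4-benzyl-3-[(2S,3S)-2-[(benzyloxy)methyl]-3-[(tert-butyldimethylsilyl)oxy]-3-(3,4-dimethoxyphenyl)propanoyl]oxazolidin-2-one | C(OCc1ccccc1)[C@@H]([C@H](O[Si](C)(C)C(C)(C)C)c1ccc(OC)c(OC)c1)C(=O)N1[C@@H](Cc2ccccc2)COC1=O | intermediate
10 | (2S,3S)-2-[(benzyloxy)methyl]-3-[(tert-butyldimethylsilyl)oxy]-3-(3,4-dimethoxyphenyl)propaneperoxoic acid (not isolated) | C(OCc1ccccc1)[C@@H]([C@H](O[Si](C)(C)C(C)(C)C)c1ccc(OC)c(OC)c1)C(=O)OO | intermediate
11 | (2S,3S)-2-[(benzyloxy)methyl]-3-[(tert-butyldimethylsilyl)oxy]-3-(3,4-dimethoxyphenyl)propanoic acid | C(OCc1ccccc1)[C@@H]([C@H](O[Si](C)(C)C(C)(C)C)c1ccc(OC)c(OC)c1)C(=O)O | intermediate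
12 | isobutyl carbonic mixed anhydride of 11 (not isolated) | C(OCc1ccccc1)[C@@H]([C@H](O[Si](C)(C)C(C)(C)C)c1ccc(OC)c(OC)c1)C(=O)OC(=O)OCC(C)C | intermediate
13 | (3S,4S)-3-[(benzyloxy)methyl]-4-[(tert-butyldimethylsilyl)oxy]-1-diazo-4-(3,4-dimethoxyphenyl)butan-2-one | C(OCc1ccccc1)[C@@H]([C@H](O[Si](C)(C)C(C)(C)C)c1ccc(OC)c(OC)c1)C(=O)C=[N+]=[N-] | intermediate
14 | (3S,4S)-3-[(benzyloxy)methyl]-1-diazo-4-(3,4-dimethoxyphenyl)-4-hydroxybutan-2-one | C(OCc1ccccc1)[C@@H]([C@H](O)c1ccc(OC)c(OC)c1)C(=O)C=[N+]=[N-] | intermediate
15 | (4S,5S)-4-[(benzyloxy)methyl]-5-(3,4-dimethoxyphenyl)oxolan-3-one (4,5-cis) | C(OCc1ccccc1)[C@@H]2C(=O)CO[C@@H]2c3ccc(OC)c(OC)c3 | intermediate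
16 | (3S,4R,5S)-4-[(benzyloxy)methyl]-5-(3,4-dimethoxyphenyl)oxolan-3-ol (all-cis) | C(OCc1ccccc1)[C@@H]2[C@H](O)CO[C@@H]2c3ccc(OC)c(OC)c3 | intermediate
17 | (3S,4R,5S)-5-(3,4-dimethoxyphenyl)-4-(hydroxymethyl)oxolan-3-ol (all-cis) | OC[C@@H]2[C@H](O)CO[C@@H]2c3ccc(OC)c(OC)c3 | intermediate
18 | 3,4-dimethoxybenzoyl chloride | COc1ccc(C(=O)Cl)cc1OC | starting material
19 | [(2S,3R,4S)-2-(3,4-dimethoxyphenyl)-4-hydroxyoxolan-3-yl]methyl 3,4-dimethoxybenzoate | COc1ccc(C(=O)OC[C@@H]2[C@H](O)CO[C@@H]2c2ccc(OC)c(OC)c2)cc1OC | target

**Totals.** Total step count: 10. Longest linear sequence: 10 steps (1 to 19).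

**Steps most likely to fail**

Risk 1, step 7. The carbenoid may be diverted from O–H insertion into cycloaddition with the electron-rich aryl ring, ylide formation at the benzyl ether oxygen or C–H insertion. The fallback sets out from 8 and comes back at 16, so it also bypasses steps 3 to 6 and step 8, and it uses no diazo compound. Transamination of 8 with MeNHOMe·HCl and AlMe3 (CH2Cl2, −20 to 0 °C) should give the Weinreb amide F1. Chloromethyllithium (ICH2Cl, MeLi·LiBr, THF, −78 °C, in excess to allow for the free hydroxyl) should convert it into the chloromethyl ketone F2. Hydroxyl-directed Evans–Saksena reduction with Me4NBH(OAc)3 (MeCN/AcOH, −30 °C) should give the 1,3-anti chlorodiol F3, in which the new carbinol already has the required configuration. Direct SN2 displacement of the primary chloride by the benzylic hydroxyl (AgOTf, Ag2O, THF, rt; 5-exo-tet) then forms the same O–CH2 bond and gives 16.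

Risk 2, step 8. Hydride may be delivered with poor facial selectivity, or the hindered borohydride may enolise the ketone and so epimerise the centre next to the carbonyl. The fallback sets out from 15 and comes back at 16. The ketone is reduced under non-basic Luche conditions (NaBH4, CeCl3·7H2O, MeOH, −78 °C) and the epimers are separated. The unwanted alcohol with the hydroxyl trans to the benzyloxymethyl group, the C3 epimer F4, is converted by Mitsunobu inversion (4-nitrobenzoic acid, PPh3, DIAD, THF) into the all-cis 4-nitrobenzoate F5. Methanolysis (K2CO3, MeOH) then gives 16, so the carbinol configuration is fixed by SN2 inversion instead of by facial selection.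

Risk 3, step 10. Acylation may not discriminate well enough between the primary and the secondary hydroxyl, or the acyl group may migrate between them. The fallback sets out from 16 and comes back at 19, replacing kinetic discrimination by a protecting-group sequence. The secondary hydroxyl is silylated (TBSCl, imidazole, DMF) to the silyl ether F6. Hydrogenolysis (H2, 10% Pd/C, EtOAc) gives the primary alcohol F7. Esterification with 18 (Et3N, DMAP, CH2Cl2) gives the silylated ester F8. Desilylation under acidic, non-migrating conditions (HF·pyridine, THF, 0 °C) gives 19.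

**Further compounds**
F1 | step 7 | (2S,3S)-2-[(benzyloxy)methyl]-3-(3,4-dimethoxyphenyl)-3-hydroxy-N-methoxy-N-methylpropanamide | C(OCc1ccccc1)[C@@H]([C@H](O)c1ccc(OC)c(OC)c1)C(=O)N(C)OC
F2 | step 7 | (3S,4S)-3-[(benzyloxy)methyl]-1-chloro-4-(3,4-dimethoxyphenyl)-4-hydroxybutan-2-one | C(OCc1ccccc1)[C@@H]([C@H](O)c1ccc(OC)c(OC)c1)C(=O)CCl
F3 | step 7 | (2S,3S,4S)-3-[(benzyloxy)methyl]-1-chloro-4-(3,4-dimethoxyphenyl)butane-2,4-diol (1,3-anti diol) | C(OCc1ccccc1)[C@@H]([C@H](O)c1ccc(OC)c(OC)c1)[C@H](O)CCl
F4 | step 8 | (3R,4R,5S)-4-[(benzyloxy)methyl]-5-(3,4-dimethoxyphenyl)oxolan-3-ol (C3 epimer of 16) | C(OCc1ccccc1)[C@@H]2[C@@H](O)CO[C@@H]2c3ccc(OC)c(OC)c3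
F5 | step 8 | 4-nitrobenzoate ester of 16 (all-cis) | C(OCc1ccccc1)[C@@H]2[C@H](OC(=O)c4ccc(cc4)[N+](=O)[O-])CO[C@@H]2c3ccc(OC)c(OC)c3
F6 | step 10 | tert-butyldimethylsilyl ether of 16 (all-cis) | C(OCc1ccccc1)[C@@H]2[C@H](O[Si](C)(C)C(C)(C)C)CO[C@@H]2c3ccc(OC)c(OC)c3
F7 | step 10 | 17 with its secondary hydroxyl as the tert-butyldimethylsilyl ether (all-cis) | OC[C@@H]2[C@H](O[Si](C)(C)C(C)(C)C)CO[C@@H]2c3ccc(OC)c(OC)c3
F8 | step 10 | tert-butyldimethylsilyl ether of 19 | COc1ccc(C(=O)OC[C@@H]2[C@H](O[Si](C)(C)C(C)(C)C)CO[C@@H]2c2ccc(OC)c(OC)c2)cc1OC
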